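**Plan**

1. Ring numbering used throughout: C1 = ketone carbon, C2 = carbon bearing CH2OH, C3 = vinylic CH, C4 = CH–O-isobutyryl, C5 = CH–i-Pr, C6 = CH–O-acyl. Retrosynthesis: the two primary alcohols become silyl ethers and the C4 isobutyrate is cut; then C1–C2 and C3–C4 are cut together, leaving a terminal propargyl ether (C2, C3, CH2O) and a γ-butyrolactone (C1, C6, C5, C4, with O4 as ring oxygen); last the C6–O acyl bond, the C6–O bond and the C5–i-Pr bond, back to a menthol-derived 5-alkoxybutenolide.
2. Enabling feature: C1 (C=O) and the oxygen on C4 stand 1,4 across C6–C5, so O4 can be folded back onto C1 as a five-membered lactone. In that ring C4 is an acylal carbon (C–Br gives a planar α-oxy radical) and C1 is an acyl donor with O4 as built-in leaving group, so an alkyne can be stitched across C4 and C1 through a 7-oxabicyclo[2.2.1]heptene hemiketal that opens to the ketone and the free C4–OH.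
3. Forward: butenolide, conjugate addition (C5), enolate hydroxylation (C6), esterification with the separately made silyl-protected 4-hydroxytiglic acid, anomeric bromide, annulation with the propargyl ether (the lactone ring opens as the only carbocycle closes), isobutyrylation of the liberated C4–OH, desilylation.
4. Stereochemistry: the l-menthyl acetal is the only source of absolute configuration; C5 comes from addition anti to the acetal alkoxy group, C6 from hydroxylation anti to i-Pr, C4 from radical addition anti to i-Pr on the lactone in the key step; the E enoate comes from a stabilised Wittig reaction.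

Key step: step 8

Remark: the menthol-derived butenolide is taken as a purchasable compound, and the anomeric bromide made later is carried as a mixture of anomers because the radical formed from it is planar ("l-menthyl" = (1R,2S,5R)-5-methyl-2-(propan-2-yl)cyclohexyl).

**Step 1**
Reactants: 1 (5R)-5-(l-menthyloxy)furan-2(5H)-one
Product: 2 (4S,5R)-5-(l-menthyloxy)-4-(propan-2-yl)oxolan-2-one (isopropyl trans to menthyloxy)
Conditions: i-PrMgCl, CuBr·SMe2 (cat.), THF, −78 to −40 °C; aq. NH4Cl
Reagents that add atoms: isopropylmagnesium chloride, CC(C)[Mg]Cl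
Why: Copper-catalysed conjugate addition of the Grignard reagent to the butenolide should deliver the isopropyl group to the β-carbon on the face anti to the neighbouring acetal alkoxy group, which sets the C5 stereocentre.

**Step 2**
Reactants: 2 (4S,5R)-5-(l-menthyloxy)-4-(propan-2-yl)oxolan-2-one
Product: 3 (3R,4R,5R)-3-hydroxy-5-(l-menthyloxy)-4-(propan-2-yl)oxolan-2-one (all-trans)
Conditions: KN(SiMe3)2, THF, −78 °C; 3-phenyl-2-(phenylsulfonyl)oxaziridine; AcOH
Reagents that add atoms: 3-phenyl-2-(phenylsulfonyl)oxaziridine, O=S(=O)(N1OC1c1ccccc1)c1ccccc1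
Why: Enolate oxidation with an N-sulfonyloxaziridine should place the hydroxyl on the enolate face anti to the adjacent isopropyl group, which sets the C6 stereocentre trans to C5.

**Step 3**
Reactants: 4 glycolaldehyde dimer (1,4-dioxane-2,5-diol); 5 ethyl 2-(triphenyl-λ5-phosphanylidene)propanoate
Product: 6 ethyl (2E)-4-hydroxy-2-methylbut-2-enoate
Conditions: CH2Cl2, reflux
Reagents that add atoms: none
Why: Wittig olefination of glycolaldehyde (released from its dimer) with the stabilised α-methyl ylide should give the E trisubstituted enoate.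

**Step 4**
Reactants: 6 ethyl (2E)-4-hydroxy-2-methylbut-2-enoate
Product: 7 ethyl (2E)-4-[(tert-butyldiphenylsilyl)oxy]-2-methylbut-2-enoate
Conditions: TBDPSCl, imidazole, CH2Cl2, 0 °C to rt
Reagents that add atoms: tert-butyl(chloro)diphenylsilane, CC(C)(C)[Si](Cl)(c1ccccc1)c1ccccc1
Why: Silyl ether protection of the primary allylic alcohol with a group robust enough for the Lewis acid of step 7.

**Step 5**
Reactants: 7 ethyl (2E)-4-[(tert-butyldiphenylsilyl)oxy]-2-methylbut-2-enoate
Product: 8 (2E)-4-[(tert-butyldiphenylsilyl)oxy]-2-methylbut-2-enoic acid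
Conditions: LiOH, THF/H2O, rt; then 1 M HCl
Reagents that add atoms: lithium hydroxide, [Li+].[OH-]
Why: Saponification of the ethyl ester should leave the silyl ether and the alkene geometry untouched.

**Step 6**
Reactants: 3 (3R,4R,5R)-3-hydroxy-5-(l-menthyloxy)-4-(propan-2-yl)oxolan-2-one; 8 (2E)-4-[(tert-butyldiphenylsilyl)oxy]-2-methylbut-2-enoic acid
Product: 9 (3R,4R,5R)-5-(l-menthyloxy)-2-oxo-4-(propan-2-yl)oxolan-3-yl (2E)-4-[(tert-butyldiphenylsilyl)oxy]-2-methylbut-2-enoate
Conditions: DCC, DMAP (cat.), CH2Cl2, 0 °C to rt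
Reagents that add atoms: none
Why: Steglich esterification of the secondary α-hydroxy lactone installs the complete C6 side chain early without touching a stereocentre.

**Step 7**
Reactants: 9 (3R,4R,5R)-5-(l-menthyloxy)-2-oxo-4-(propan-2-yl)oxolan-3-yl (2E)-4-[(tert-butyldiphenylsilyl)oxy]-2-methylbut-2-enoate
Product: 10 (3R,4R)-5-bromo-2-oxo-4-(propan-2-yl)oxolan-3-yl (2E)-4-[(tert-butyldiphenylsilyl)oxy]-2-methylbut-2-enoate (both anomers, used crude)
Conditions: Me2BBr, CH2Cl2, −78 to 0 °C; volatiles removed in vacuo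
Reagents that add atoms: bromodimethylborane, CB(C)Br
Why: Acetal cleavage by a dialkylboron bromide should exchange the exocyclic alkoxy group for bromide through the ring-oxygen-stabilised oxocarbenium ion, with boron taking up the menthyl oxide and the esters and TBDPS ether inert at low temperature.

**Step 8**
Reactants: 10 (3R,4R)-5-bromo-2-oxo-4-(propan-2-yl)oxolan-3-yl (2E)-4-[(tert-butyldiphenylsilyl)oxy]-2-methylbut-2-enoate; 11 tert-butyldimethyl(prop-2-yn-1-yloxy)silane
Product: 13 (1R,5S,6S)-3-{[(tert-butyldimethylsilyl)oxy]methyl}-5-hydroxy-2-oxo-6-(propan-2-yl)cyclohex-3-en-1-yl (2E)-4-[(tert-butyldiphenylsilyl)oxy]-2-methylbut-2-enoate, via bridged hemiketal alkoxide 12 (not isolated)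
Conditions: 11 (excess), NiBr2(dme) (cat.), 4,4′-di-tert-butyl-2,2′-bipyridine (cat.), Mn powder, DMA/THF, 25 °C; aq. NH4Cl
Reagents that add atoms: none
Why: Proposed new method: a nickel-catalysed reductive radical [4+2] annulation in which low-valent nickel abstracts bromine from the acylal carbon of 10, the planar α-oxy radical adds to the terminal carbon of alkyne 11 (C3–C4 bond), the vinyl radical (or the alkenyl bromide formed from it by atom transfer) is taken up as an alkenylnickel, and this adds across the lactone C=O (C1–C2 bond) to give hemiketal alkoxide 12, whose collapse expels the ring oxygen as the C4 alkoxide while Mn returns nickel to the low-valent state. The closest known reaction types are the nickel-catalysed reductive addition of anomeric radicals from α-bromo ethers to terminal alkynes with capture of the vinyl radical at nickel, and the intramolecular acyl substitution of esters by alkenylnickel species in alkyne annulations that give cyclopentenones; their union on a lactone whose ring oxygen is the leaving group has not been shown. The only ring closed is the carbocycle, by 6-exo-trig attack of the alkenyl carbon on the lactone carbonyl through the 7-oxabicyclo[2.2.1]heptene 12, the same bridged topology through which stabilised anions acylate themselves on a lactone carbonyl in the Hauser annulation. The new stereocentre C4 is set in the radical addition, which should occur on the face of the five-membered ring opposite the adjacent isopropyl group (1,2-trans induction in cyclic radicals), so both anomers of 10 converge and the carbinol oxygen ends cis to isopropyl; C5 and C6 are not touched. The step needs addition at the terminal alkyne carbon (secured by the unsubstituted terminus and the more stable α-substituted vinyl radical), a cis relation of nickel and C4 on the new alkene (secured by fast inversion of the vinyl radical and E/Z equilibration of the alkenylnickel, only the cis isomer being able to cyclise), and acylation by the lactone instead of the enoate (secured by ring size and by the lower electrophilicity of the conjugated α-branched ester).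

**Step 9**
Reactants: 13 (1R,5S,6S)-3-{[(tert-butyldimethylsilyl)oxy]methyl}-5-hydroxy-2-oxo-6-(propan-2-yl)cyclohex-3-en-1-yl (2E)-4-[(tert-butyldiphenylsilyl)oxy]-2-methylbut-2-enoate
Product: 14 (1R,5S,6S)-3-{[(tert-butyldimethylsilyl)oxy]methyl}-5-[(2-methylpropanoyl)oxy]-2-oxo-6-(propan-2-yl)cyclohex-3-en-1-yl (2E)-4-[(tert-butyldiphenylsilyl)oxy]-2-methylbut-2-enoate
Conditions: (i-PrCO)2O, DMAP (cat.), pyridine, CH2Cl2, 0 °C
Reagents that add atoms: 2-methylpropanoic anhydride, CC(C)C(=O)OC(=O)C(C)C
Why: DMAP-catalysed acylation of the only free hydroxyl, the allylic C4–OH released in step 8, should proceed without change at C6, whose trans-diequatorial arrangement with isopropyl is the stable one.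

**Step 10**
Reactants: 14 (1R,5S,6S)-3-{[(tert-butyldimethylsilyl)oxy]methyl}-5-[(2-methylpropanoyl)oxy]-2-oxo-6-(propan-2-yl)cyclohex-3-en-1-yl (2E)-4-[(tert-butyldiphenylsilyl)oxy]-2-methylbut-2-enoate
Product: 15 (1R,5S,6S)-3-(hydroxymethyl)-5-[(2-methylpropanoyl)oxy]-2-oxo-6-(propan-2-yl)cyclohex-3-en-1-yl (2E)-4-hydroxy-2-methylbut-2-enoate (CNP0254776.1)
Conditions: HF·pyridine, pyridine, THF, 0 °C to rt
Reagents that add atoms: none
Why: Buffered fluoride desilylation should remove both primary silyl ethers while sparing the three esters, the enone and the α-acyloxy ketone stereocentre.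

**Compound list**

1 | (5R)-5-{[(1R,2S,5R)-5-methyl-2-(propan-2-yl)cyclohexyl]oxy}furan-2(5H)-one | O=C1O[C@@H](O[C@@H]2C[C@H](C)CC[C@H]2C(C)C)C=C1 | starting material
2 | (4S,5R)-5-(l-menthyloxy)-4-(propan-2-yl)oxolan-2-one | O=C1C[C@@H](C(C)C)[C@H](O[C@@H]2C[C@H](C)CC[C@H]2C(C)C)O1 | intermediate
3 | (3R,4R,5R)-3-hydroxy-5-(l-menthyloxy)-4-(propan-2-yl)oxolan-2-one | O[C@H]1C(=O)O[C@@H](O[C@@H]2C[C@H](C)CC[C@H]2C(C)C)[C@@H]1C(C)C | intermediate
4 | glycolaldehyde dimer (1,4-dioxane-2,5-diol) | OC1COC(O)CO1 | starting material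
5 | ethyl 2-(triphenyl-λ5-phosphanylidene)propanoate | CCOC(=O)C(C)=P(c1ccccc1)(c1ccccc1)c1ccccc1 | starting material
6 | ethyl (2E)-4-hydroxy-2-methylbut-2-enoate | C/C(=C\CO)C(=O)OCC | intermediate
7 | ethyl (2E)-4-[(tert-butyldiphenylsilyl)oxy]-2-methylbut-2-enoate | C/C(=C\CO[Si](c1ccccc1)(c1ccccc1)C(C)(C)C)C(=O)OCC | intermediate
8 | (2E)-4-[(tert-butyldiphenylsilyl)oxy]-2-methylbut-2-enoic acid | C/C(=C\CO[Si](c1ccccc1)(c1ccccc1)C(C)(C)C)C(=O)O | intermediate
9 | (3R,4R,5R)-5-(l-menthyloxy)-2-oxo-4-(propan-2-yl)oxolan-3-yl (2E)-4-[(tert-butyldiphenylsilyl)oxy]-2-methylbut-2-enoate | C/C(=C\CO[Si](c1ccccc1)(c1ccccc1)C(C)(C)C)C(=O)O[C@H]1C(=O)O[C@@H](O[C@@H]2C[C@H](C)CC[C@H]2C(C)C)[C@@H]1C(C)C | intermediate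
10 | (3R,4R)-5-bromo-2-oxo-4-(propan-2-yl)oxolan-3-yl (2E)-4-[(tert-butyldiphenylsilyl)oxy]-2-methylbut-2-enoate, both anomers | C/C(=C\CO[Si](c1ccccc1)(c1ccccc1)C(C)(C)C)C(=O)O[C@H]1C(=O)OC(Br)[C@@H]1C(C)C | intermediate
11 | tert-butyldimethyl(prop-2-yn-1-yloxy)silane | C#CCO[Si](C)(C)C(C)(C)C | starting material
12 | 1-hydroxy-2-{[(tert-butyldimethylsilyl)oxy]methyl}-5-exo-(propan-2-yl)-7-oxabicyclo[2.2.1]hept-2-en-6-endo-yl (2E)-4-[(tert-butyldiphenylsilyl)oxy]-2-methylbut-2-enoate (bridged hemiketal, present as its metal alkoxide) | C/C(=C\CO[Si](c1ccccc1)(c1ccccc1)C(C)(C)C)C(=O)O[C@H]1[C@@]2(O)C(CO[Si](C)(C)C(C)(C)C)=C[C@H](O2)[C@@H]1C(C)C | intermediate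
13 | (1R,5S,6S)-3-{[(tert-butyldimethylsilyl)oxy]methyl}-5-hydroxy-2-oxo-6-(propan-2-yl)cyclohex-3-en-1-yl (2E)-4-[(tert-butyldiphenylsilyl)oxy]-2-methylbut-2-enoate | C/C(=C\CO[Si](c1ccccc1)(c1ccccc1)C(C)(C)C)C(=O)O[C@H]1C(=O)C(CO[Si](C)(C)C(C)(C)C)=C[C@H](O)[C@@H]1C(C)C | intermediate
14 | (1R,5S,6S)-3-{[(tert-butyldimethylsilyl)oxy]methyl}-5-[(2-methylpropanoyl)oxy]-2-oxo-6-(propan-2-yl)cyclohex-3-en-1-yl (2E)-4-[(tert-butyldiphenylsilyl)oxy]-2-methylbut-2-enoate | C/C(=C\CO[Si](c1ccccc1)(c1ccccc1)C(C)(C)C)C(=O)O[C@H]1C(=O)C(CO[Si](C)(C)C(C)(C)C)=C[C@H](OC(=O)C(C)C)[C@@H]1C(C)C | intermediate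
15 | (1R,5S,6S)-3-(hydroxymethyl)-5-[(2-methylpropanoyl)oxy]-2-oxo-6-(propan-2-yl)cyclohex-3-en-1-yl (2E)-4-hydroxy-2-methylbut-2-enoate | C/C(=C\CO)C(=O)O[C@H]1C(=O)C(CO)=C[C@H](OC(=O)C(C)C)[C@@H]1C(C)C | target

**Totals and risks**

Total step count: 10. Longest linear sequence: 8 steps (steps 3, 4, 5, 6, 7, 8, 9, 10).

Steps most likely to fail:

Step 8. The anomeric radical may be reduced or may dimerise before it adds to the alkyne, the vinyl radical may abstract hydrogen, or the alkenylnickel may lose silanolate (allene formation) instead of adding across the lactone carbonyl. The fallback sets out from 10 and comes back at 13, making the ring bonds one at a time by known reactions. Nickel-catalysed reductive cross-coupling of 10 with vinyl bromide (NiBr2(dme), bipyridine ligand, Zn, DMA) should give (3R,4S,5S)-5-ethenyl-2-oxo-4-(propan-2-yl)oxolan-3-yl (2E)-4-[(tert-butyldiphenylsilyl)oxy]-2-methylbut-2-enoate F1, with the vinyl group trans to isopropyl. Addition of [3-{[tert-butyl(dimethyl)silyl]oxy}prop-1-en-2-yl]lithium F2 (from the 2-bromoallyl silyl ether and t-BuLi) to the lactone carbonyl at −90 °C should give, after work-up, the open hydroxy dienone (4R,5S,6S)-2-{[(tert-butyldimethylsilyl)oxy]methyl}-6-hydroxy-3-oxo-5-(propan-2-yl)octa-1,7-dien-4-yl (2E)-4-[(tert-butyldiphenylsilyl)oxy]-2-methylbut-2-enoate F3. Ring-closing metathesis with the second-generation Hoveyda–Grubbs catalyst in toluene at 80 °C then closes C2=C3 and gives 13.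

Step 7. The anomeric bromide may lose HBr to an enol lactone, or the silyl ether may be attacked by the Lewis acid before the deactivated acetal is cleaved. The fallback sets out from 9 and comes back at 10 by hydrolysis followed by halogenation instead of direct exchange. Aqueous trifluoroacetic acid should hydrolyse the acetal to the hemiacylal (3R,4R)-5-hydroxy-2-oxo-4-(propan-2-yl)oxolan-3-yl (2E)-4-[(tert-butyldiphenylsilyl)oxy]-2-methylbut-2-enoate F4 (anomeric mixture), and an Appel reaction (CBr4, PPh3, CH2Cl2, 0 °C) then gives 10.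

Step 6. Acylation of the hindered secondary alcohol by the α-branched conjugated acid may be slow, with rearrangement of the activated acid to the N-acylurea. The fallback sets out from 3 and comes back at 9 by building the enoate on the lactone. Carbodiimide coupling of 3 with 2-(diethoxyphosphoryl)propanoic acid should give (3R,4R,5R)-5-(l-menthyloxy)-2-oxo-4-(propan-2-yl)oxolan-3-yl 2-(diethoxyphosphoryl)propanoate F5 (both epimers at the phosphonate carbon). A Horner–Wadsworth–Emmons reaction of F5 with (tert-butyldiphenylsilyloxy)acetaldehyde (LiCl, DBU, MeCN) should then give the E enoate 9.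

Further compounds
F1 | step 8 | (3R,4S,5S)-5-ethenyl-2-oxo-4-(propan-2-yl)oxolan-3-yl (2E)-4-[(tert-butyldiphenylsilyl)oxy]-2-methylbut-2-enoate | C/C(=C\CO[Si](c1ccccc1)(c1ccccc1)C(C)(C)C)C(=O)O[C@H]1C(=O)O[C@@H](C=C)[C@@H]1C(C)C
F2 | step 8 | [3-{[tert-butyl(dimethyl)silyl]oxy}prop-1-en-2-yl]lithium | [Li]C(=C)CO[Si](C)(C)C(C)(C)C
F3 | step 8 | (4R,5S,6S)-2-{[(tert-butyldimethylsilyl)oxy]methyl}-6-hydroxy-3-oxo-5-(propan-2-yl)octa-1,7-dien-4-yl (2E)-4-[(tert-butyldiphenylsilyl)oxy]-2-methylbut-2-enoate | C/C(=C\CO[Si](c1ccccc1)(c1ccccc1)C(C)(C)C)C(=O)O[C@@H](C(=O)C(=C)CO[Si](C)(C)C(C)(C)C)[C@@H](C(C)C)[C@@H](O)C=C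
F4 | step 7 | (3R,4R)-5-hydroxy-2-oxo-4-(propan-2-yl)oxolan-3-yl (2E)-4-[(tert-butyldiphenylsilyl)oxy]-2-methylbut-2-enoate, both anomers | C/C(=C\CO[Si](c1ccccc1)(c1ccccc1)C(C)(C)C)C(=O)O[C@H]1C(=O)OC(O)[C@@H]1C(C)C
F5 | step 6 | (3R,4R,5R)-5-(l-menthyloxy)-2-oxo-4-(propan-2-yl)oxolan-3-yl 2-(diethoxyphosphoryl)propanoate | CCOP(=O)(OCC)C(C)C(=O)O[C@H]1C(=O)O[C@@H](O[C@@H]2C[C@H](C)CC[C@H]2C(C)C)[C@@H]1C(C)C
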